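**Plan** (cembrane numbering: ring C1–C14; lactone C15/C16/C17 on C1 and C2; acetate on C7; O–O bridge from C8 to C11; methyls C18, C19, C20 on C4, C8, C12)

- Feature used: C8 is the fully substituted carbon of the 1,2-dioxane (C8–C9–C10–C11–O–O) and bears a peroxy oxygen, so it can be a cyclic peroxycarbenium ion. C7 bears the acetate, which is the Baeyer–Villiger trace of an acetyl group, so C7 can be the nucleophilic α-carbon of a methyl ketone.
- Cuts, in retrosynthetic order: C7–O (Baeyer–Villiger), C7–C8 (macrocycle), C11–O and C8–O of the dioxane, C1–C2 plus the lactone C–O, C12=C13, C3=C4.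
- Forward: west enal 4 (3 steps) and east allyl bromide 17 (7 steps) are joined with formation of the lactone, then the dioxane is built, then the 14-membered ring is closed at C7–C8, then the acetyl helper is turned into the acetate.
- Stereochemistry: C11 comes from (R)-5-oxotetrahydrofuran-2-carboxylic acid and is inverted to S by SN2 perhydrolysis. C12=C13 (Z) comes from a Wittig reaction on an α-oxygenated methyl ketone, C3=C4 (E) from syn carboalumination.
- C1 and C2 come from a ligand-controlled, syn-selective chromium allylation. C8 and C7 are set in the ring closure, and the Baeyer–Villiger step retains C7.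

Key step: step 14

Remark: 19 equilibrates with its five-membered cyclic hemiketal and is drawn open; salt 8 is taken as a catalogue reagent (otherwise one step from (3-bromopropoxy)(tert-butyl)dimethylsilane and PPh3).

**Step 1**
Reactants: 1 2-(3-chloropropyl)-2-methyl-1,3-dioxolane
Product: 2 2-methyl-2-(pent-4-yn-1-yl)-1,3-dioxolane
Conditions: LiC≡CH·H2NCH2CH2NH2, DMSO, rt
Reagents that add atoms: lithium acetylide–ethylenediamine complex, [Li+].[C-]#C.NCCN
Why: SN2 alkylation of the acetylide by the primary chloride (alkyne alkylation) should install C3 and C4 while the future acetyl group stays masked as the dioxolane.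

**Step 2**
Reactants: 2 2-methyl-2-(pent-4-yn-1-yl)-1,3-dioxolane
Product: 3 (E)-3-methyl-6-(2-methyl-1,3-dioxolan-2-yl)hex-2-en-1-ol
Conditions: AlMe3, Cp2ZrCl2 (cat.), H2O (1 equiv), CH2Cl2, −23 °C; then n-BuLi, (CH2O)n, THF
Reagents that add atoms: trimethylaluminium, C[Al](C)C; formaldehyde (from paraformaldehyde), C=O
Why: Zirconium-catalysed Negishi carboalumination adds methyl and aluminium syn across the terminal alkyne with methyl on the internal carbon and the alkenylalanate is hydroxymethylated with retention, which should fix the E geometry of C3=C4 and deliver C18 and C2.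

**Step 3**
Reactants: 3 (E)-3-methyl-6-(2-methyl-1,3-dioxolan-2-yl)hex-2-en-1-ol
Product: 4 (E)-3-methyl-6-(2-methyl-1,3-dioxolan-2-yl)hex-2-enal
Conditions: MnO2, CH2Cl2, rt
Reagents that add atoms: none
Why: MnO2 oxidises only the allylic alcohol (allylic oxidation) and should leave the E geometry and the dioxolane untouched.

**Step 4**
Reactants: 5 (R)-5-oxotetrahydrofuran-2-carboxylic acid
Product: 7 (R)-5-acetyldihydrofuran-2(3H)-one, via acid chloride 6 (not isolated)
Conditions: (COCl)2, DMF (cat.), CH2Cl2, 0 °C → rt; then Me2CuLi, Et2O–THF, −78 °C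
Reagents that add atoms: lithium dimethylcuprate, [Li+].C[Cu-]C
Why: The acid chloride reacts with the Gilman cuprate to the methyl ketone and stops there at −78 °C (acyl substitution), the lactone and the chiral-pool stereocentre (future C11) being unaffected.

**Step 5**
Reactants: 7 (R)-5-acetyldihydrofuran-2(3H)-one; 8 [3-(tert-butyldimethylsilyloxy)propyl]triphenylphosphonium bromide
Product: 9 (R)-5-[(Z)-5-(tert-butyldimethylsilyloxy)pent-2-en-2-yl]dihydrofuran-2(3H)-one
Conditions: NaN(SiMe3)2, THF, −78 → 0 °C
Reagents that add atoms: none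
Why: Wittig olefination of an α-oxygenated methyl ketone with a salt-free non-stabilised ylide is Z-selective for the trisubstituted alkene, so C14 should end up cis to C11 (C12=C13 Z), and the fast addition at −78 °C should outrun enolisation at C11.

**Step 6**
Reactants: 9 (R)-5-[(Z)-5-(tert-butyldimethylsilyloxy)pent-2-en-2-yl]dihydrofuran-2(3H)-one
Product: 11 (5R)-2-methoxy-2-methyl-5-[(Z)-5-(tert-butyldimethylsilyloxy)pent-2-en-2-yl]tetrahydrofuran (both C2 epimers), via lactol 10 (not isolated)
Conditions: MeLi (1.05 equiv), THF, −78 °C; AcOH; then MeOH, PPTS (cat.), rt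
Reagents that add atoms: methyllithium, [Li]C; methanol, CO
Why: One equivalent of MeLi adds once to the γ-lactone because the lithium lactolate persists at −78 °C (lactone-to-lactol addition, bringing in C19), and acid-catalysed acetalisation with methanol then locks C11–O and the C8 ketone together as a cyclic methyl ketal that tolerates the following steps.

**Step 7**
Reactants: 11 cyclic methyl ketal silyl ether
Product: 12 (Z)-4-[(2R)-5-methoxy-5-methyltetrahydrofuran-2-yl]pent-3-en-1-ol
Conditions: Bu4NF, THF, 0 °C
Reagents that add atoms: none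
Why: Fluoride cleaves the primary silyl ether (desilylation) without touching the cyclic ketal.

**Step 8**
Reactants: 12 (Z)-4-[(2R)-5-methoxy-5-methyltetrahydrofuran-2-yl]pent-3-en-1-ol
Product: 13 (Z)-4-[(2R)-5-methoxy-5-methyltetrahydrofuran-2-yl]pent-3-enal
Conditions: Dess–Martin periodinane, pyridine, CH2Cl2, 0 °C
Reagents that add atoms: none
Why: Buffered Dess–Martin oxidation gives the β,γ-unsaturated aldehyde under non-acidic conditions that should not move C12=C13 into conjugation, and the aldehyde is used at once.

**Step 9**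
Reactants: 13 (Z)-4-[(2R)-5-methoxy-5-methyltetrahydrofuran-2-yl]pent-3-enal; 14 methyl propiolate
Product: 16 methyl (Z)-3-hydroxy-6-[(2R)-5-methoxy-5-methyltetrahydrofuran-2-yl]-2-methylidenehept-5-enoate (both C3 epimers), via vinylalane 15 (not isolated)
Conditions: 14, i-Bu2AlH, N-methylmorpholine N-oxide, THF, 0 °C; then 13, 0 °C → rt
Reagents that add atoms: none
Why: Hydroalumination of the propiolate gives the α-alumino acrylate, which adds 1,2 to the aldehyde to give the Baylis–Hillman-type adduct without an amine catalyst that could isomerise the β,γ-unsaturated aldehyde, and the new carbinol centre is erased in step 10.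

**Step 10**
Reactants: 16 Baylis–Hillman-type hydroxy ester
Product: 17 methyl (2Z,5Z)-2-(bromomethyl)-6-[(2R)-5-methoxy-5-methyltetrahydrofuran-2-yl]hepta-2,5-dienoate
Conditions: N-bromosuccinimide, Me2S, CH2Cl2, 0 °C → rt
Reagents that add atoms: N-bromosuccinimide, O=C1CCC(=O)N1Br
Why: The alkoxysulfonium salt (Corey–Kim-type activation) is displaced by bromide with allylic transposition (SN2′), which should give the thermodynamically preferred (Z)-2-(bromomethyl)-2-enoate with C14 cis to the CH2Br group.

**Step 11**
Reactants: 4 (E)-3-methyl-6-(2-methyl-1,3-dioxolan-2-yl)hex-2-enal; 17 allyl bromide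
Product: 19 (4S,5S)-4-[(2Z,4R)-4-hydroxy-3-methyl-7-oxooct-2-en-1-yl]-3-methylidene-5-[(E)-2-methyl-6-oxohept-1-en-1-yl]dihydrofuran-2(3H)-one, via silyl ether adduct 18 (not isolated)
Conditions: CrCl2 (10 mol %), chiral tridentate carbazole bis(oxazoline) ligand (12 mol %, antipode chosen for 1S,2S), Mn powder, i-Pr2NEt, Me3SiCl, THF, rt; then TsOH·H2O, acetone–H2O, rt
Reagents that add atoms: water, O
Why: Catalytic asymmetric Nozaki–Hiyama–Kishi 2-(alkoxycarbonyl)allylation, in which the γ-substituted allylchromium reagent (substituent trans to the ester) adds through C1 in a chair transition state to the syn adduct and the ligand on chromium selects the aldehyde face so that C1 and C2 should both be S, after which the acidic work-up removes the silyl ether, closes the cis-fused α-methylene-γ-butyrolactone and hydrolyses both ketals.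

**Step 12**
Reactants: 19 seco hydroxy diketone lactone
Product: 22 (4S,5S)-4-{(Z)-3-[(3S)-6-hydroxy-6-methyl-1,2-dioxan-3-yl]but-2-en-1-yl}-3-methylidene-5-[(E)-2-methyl-6-oxohept-1-en-1-yl]dihydrofuran-2(3H)-one (both C6 epimers of the dioxane), via mesylate 20 (not isolated), via hydroperoxide 21 (not isolated)
Conditions: MsCl, Et3N, CH2Cl2, −65 °C; then anhydrous H2O2 (excess), Et2O, −100 → −40 °C
Reagents that add atoms: hydrogen peroxide, OO
Why: The allylic mesylate is displaced by hydrogen peroxide at low temperature with inversion (SN2 perhydrolysis of a sulfonate), which should set C11 as S, and the γ-hydroperoxy ketone closes spontaneously on the C8 ketone to the six-membered peroxy hemiketal.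

**Step 13**
Reactants: 22 peroxy hemiketal
Product: 23 (4S,5S)-4-{(Z)-3-[(3S)-6-methoxy-6-methyl-1,2-dioxan-3-yl]but-2-en-1-yl}-3-methylidene-5-[(E)-2-methyl-6-oxohept-1-en-1-yl]dihydrofuran-2(3H)-one (both C6 epimers of the dioxane)
Conditions: MeOH, PPTS (cat.), rt
Reagents that add atoms: methanol, CO
Why: Acid-catalysed exchange of the hemiketal hydroxyl for methoxy (peroxyketal formation) puts a leaving group on C8, both C8 epimers being equally useful because C8 becomes planar in step 14.

**Step 14**
Reactants: 23 methyl peroxyketal with the C7 methyl ketone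
Product: 25 (1S,2S,3E,7R,8R,11S,12Z)-7-acetyl-8,11-epidioxycembra-3,12,15(17)-trien-16,2-olide, via enol silane 24 (not isolated)
Conditions: i-Pr2NEt (1.5 equiv), Me3SiOTf (3 equiv), CH2Cl2 (1 mM, slow addition of 23), −78 → −30 °C
Reagents that add atoms: none
Why: Proposed new method: Me3SiOTf with i-Pr2NEt should convert the C7 methyl ketone into its more substituted silyl enol ether 24 and ionise the methoxy group at C8 of the 3-methoxy-1,2-dioxane to a cyclic peroxycarbenium ion (C8=O+–O, stabilised by the ring peroxide oxygen), which the tethered enol silane attacks through C7 in a Mukaiyama-type addition. The closest known reactions are the intermolecular Lewis-acid additions of enol silanes and silyl ketene acetals to 3-alkoxy-1,2-dioxanes and 1,2-dioxolanes and the one-pot silyl triflate/amine enol silane formation–acetal addition, neither shown in ring-closing mode at a peroxycarbenium ion. One ring is closed, the 14-membered carbocycle C1–C14, exo with respect to the enol double bond (the acetyl carbon stays outside the ring), with the preformed dioxane left as the O–O bridge between C8 and C11. C8 should become R because attack along the axial direction of the half-chair cation with the C11 alkenyl group pseudo-equatorial puts C7 cis to C12, the face the tether reaches, and C7 should become R through an open transition state in which H7 lies over the dioxane ring, the silyloxy-bearing enol carbon sits in the open sector between the ring oxygen and C19, and C6 lies between C19 and C9. The step needs ring closure over oligomerisation (high dilution, slow addition), enolisation towards C7 instead of the methyl group (the trisubstituted enol silane is favoured under the equilibrating silyl triflate conditions and is the stronger nucleophile) and capture of the cation by the enol silane instead of the C12=C13 alkene (the enol silane is the far better nucleophile).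

**Step 15**
Reactants: 25 macrocyclic β-peroxy methyl ketone
Product: 26 (1S,2S,3E,7R,8R,11S,12Z)-7-acetoxy-8,11-epidioxycembra-3,12,15(17)-trien-16,2-olide (CNP0238885.8)
Conditions: Me3SiOOSiMe3, SnCl4 (cat.), trans-cyclohexane-1,2-diamine (cat.), 4 Å MS, CH2Cl2, 0 °C → rt
Reagents that add atoms: bis(trimethylsilyl) peroxide, C[Si](C)(C)OO[Si](C)(C)C
Why: Baeyer–Villiger oxidation with bis(trimethylsilyl) peroxide under Lewis-acid catalysis, a combination that does not epoxidise alkenes, should insert oxygen between C7 and the acetyl carbon because the secondary carbon migrates in preference to methyl and with retention, turning the helper acetyl group into the C7 acetate.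

**Compound list**

1 | 2-(3-chloropropyl)-2-methyl-1,3-dioxolane | CC1(CCCCl)OCCO1 | starting material
2 | 2-methyl-2-(pent-4-yn-1-yl)-1,3-dioxolane | CC1(CCCC#C)OCCO1 | intermediate
3 | (E)-3-methyl-6-(2-methyl-1,3-dioxolan-2-yl)hex-2-en-1-ol | OC/C=C(\C)CCCC1(C)OCCO1 | intermediate
4 | (E)-3-methyl-6-(2-methyl-1,3-dioxolan-2-yl)hex-2-enal | O=C/C=C(\C)CCCC1(C)OCCO1 | intermediate
5 | (R)-5-oxotetrahydrofuran-2-carboxylic acid | OC(=O)[C@H]1CCC(=O)O1 | starting material
6 | (R)-5-oxotetrahydrofuran-2-carbonyl chloride | ClC(=O)[C@H]1CCC(=O)O1 | intermediate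
7 | (R)-5-acetyldihydrofuran-2(3H)-one | CC(=O)[C@H]1CCC(=O)O1 | intermediate
8 | [3-(tert-butyldimethylsilyloxy)propyl]triphenylphosphonium bromide | CC(C)(C)[Si](C)(C)OCCC[P+](c1ccccc1)(c1ccccc1)c1ccccc1.[Br-] | starting material
9 | (R)-5-[(Z)-5-(tert-butyldimethylsilyloxy)pent-2-en-2-yl]dihydrofuran-2(3H)-one | C/C(=C/CCO[Si](C)(C)C(C)(C)C)[C@H]1CCC(=O)O1 | intermediate
10 | (5R)-5-[(Z)-5-(tert-butyldimethylsilyloxy)pent-2-en-2-yl]-2-methyltetrahydrofuran-2-ol (lactol, both C2 epimers) | CC1(O)CC[C@@H](O1)/C(C)=C\CCO[Si](C)(C)C(C)(C)C | intermediate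
11 | (5R)-2-methoxy-2-methyl-5-[(Z)-5-(tert-butyldimethylsilyloxy)pent-2-en-2-yl]tetrahydrofuran (both C2 epimers) | COC1(C)CC[C@@H](O1)/C(C)=C\CCO[Si](C)(C)C(C)(C)C | intermediate
12 | (Z)-4-[(2R)-5-methoxy-5-methyltetrahydrofuran-2-yl]pent-3-en-1-ol | COC1(C)CC[C@@H](O1)/C(C)=C\CCO | intermediate
13 | (Z)-4-[(2R)-5-methoxy-5-methyltetrahydrofuran-2-yl]pent-3-enal | COC1(C)CC[C@@H](O1)/C(C)=C\CC=O | intermediate
14 | methyl propiolate | C#CC(=O)OC | starting material
15 | methyl 2-(diisobutylalumanyl)acrylate | C=C(C(=O)OC)[Al](CC(C)C)CC(C)C | intermediate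
16 | methyl (Z)-3-hydroxy-6-[(2R)-5-methoxy-5-methyltetrahydrofuran-2-yl]-2-methylidenehept-5-enoate (both C3 epimers) | COC1(C)CC[C@@H](O1)/C(C)=C\CC(O)C(=C)C(=O)OC | intermediate
17 | methyl (2Z,5Z)-2-(bromomethyl)-6-[(2R)-5-methoxy-5-methyltetrahydrofuran-2-yl]hepta-2,5-dienoate | COC1(C)CC[C@@H](O1)/C(C)=C\C/C=C(\CBr)C(=O)OC | intermediate
18 | syn allylation adduct: methyl 2-methylidene ester with C1 (S), C2 (S)-OSiMe3, both ketals intact | COC(=O)C(=C)[C@H](C/C=C(/C)[C@H]1CCC(C)(OC)O1)[C@@H](O[Si](C)(C)C)/C=C(\C)CCCC2(C)OCCO2 | intermediate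
19 | (4S,5S)-4-[(2Z,4R)-4-hydroxy-3-methyl-7-oxooct-2-en-1-yl]-3-methylidene-5-[(E)-2-methyl-6-oxohept-1-en-1-yl]dihydrofuran-2(3H)-one | C=C1C(=O)O[C@@H](/C=C(\C)CCCC(C)=O)[C@H]1C/C=C(/C)[C@H](O)CCC(C)=O | intermediate
20 | (11R)-methanesulfonate of 19 | C=C1C(=O)O[C@@H](/C=C(\C)CCCC(C)=O)[C@H]1C/C=C(/C)[C@H](OS(C)(=O)=O)CCC(C)=O | intermediate
21 | (11S)-hydroperoxide (open γ-hydroperoxy ketone) | C=C1C(=O)O[C@@H](/C=C(\C)CCCC(C)=O)[C@H]1C/C=C(/C)[C@@H](OO)CCC(C)=O | intermediate
22 | (4S,5S)-4-{(Z)-3-[(3S)-6-hydroxy-6-methyl-1,2-dioxan-3-yl]but-2-en-1-yl}-3-methylidene-5-[(E)-2-methyl-6-oxohept-1-en-1-yl]dihydrofuran-2(3H)-one | C=C1C(=O)O[C@@H](/C=C(\C)CCCC(C)=O)[C@H]1C/C=C(/C)[C@@H]2CCC(C)(O)OO2 | intermediate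
23 | (4S,5S)-4-{(Z)-3-[(3S)-6-methoxy-6-methyl-1,2-dioxan-3-yl]but-2-en-1-yl}-3-methylidene-5-[(E)-2-methyl-6-oxohept-1-en-1-yl]dihydrofuran-2(3H)-one | C=C1C(=O)O[C@@H](/C=C(\C)CCCC(C)=O)[C@H]1C/C=C(/C)[C@@H]2CCC(C)(OC)OO2 | intermediate
24 | (Z)-trimethylsilyl enol ether of 23 at C7 | C=C1C(=O)O[C@@H](/C=C(\C)CC/C=C(/C)O[Si](C)(C)C)[C@H]1C/C=C(/C)[C@@H]2CCC(C)(OC)OO2 | intermediate
25 | (1S,2S,3E,7R,8R,11S,12Z)-7-acetyl-8,11-epidioxycembra-3,12,15(17)-trien-16,2-olide | C=C1C(=O)O[C@H]2/C=C(\C)CC[C@@H](C(C)=O)[C@@]3(C)CC[C@H](OO3)/C(C)=C\C[C@@H]12 | intermediate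
26 | (1S,2S,3E,7R,8R,11S,12Z)-7-acetoxy-8,11-epidioxycembra-3,12,15(17)-trien-16,2-olide (CNP0238885.8) | C=C1C(=O)O[C@H]2/C=C(\C)CC[C@@H](OC(C)=O)[C@@]3(C)CC[C@H](OO3)/C(C)=C\C[C@@H]12 | target

**Totals**

Total steps: 15. Longest linear sequence: 12 steps (5 → 26, steps 4–15).

**Steps most likely to fail**

1. Step 14 (Proposed new method). What may go wrong: oligomerisation instead of ring closure; capture of the C8 cation by the C12=C13 alkene; enolisation towards the methyl terminus, which would close a 16-membered ring; poor facial selectivity at the enol carbon C7. The fallback uses known chemistry only: the C7–C8 bond is made between two half-size partners and the ring is closed at C3=C4 by olefin metathesis. It sets out from 17. Allylation of acrolein under the step 11 conditions should give the vinyl lactone F1, and the step 12 and step 13 conditions should turn it into the methyl peroxyketal F2. 6-Methylhept-6-en-2-one is converted with Me3SiCl, NaI and Et3N in MeCN into its internal (Z)-enol silane F3. Me3SiOTf-mediated addition of F3 to F2 in CH2Cl2 at −78 °C, the established intermolecular reaction of enol silanes with 3-alkoxy-1,2-dioxanes, should give the β-peroxy ketone F4, with C8 set by axial attack and the C7 epimers to be separated. The step 15 conditions should then give the acetate F5. Ring-closing metathesis with the second-generation Grubbs catalyst (H2IMes)(PCy3)Cl2Ru=CHPh at high dilution closes C3=C4, the E isomer is separated, and the route is rejoined at 26.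

2. Step 12. What may go wrong: ionisation of the allylic mesylate with loss of configuration at C11 or allylic transposition, and internal capture of C11 by the C8 carbonyl oxygen instead of hydrogen peroxide. The fallback replaces neutral hydrogen peroxide by an anionic, protected peroxide nucleophile. It sets out from 19: the mesylate 20 is made as before and displaced at 0 °C in DMF by the caesium salt (CsOH) of 2-methoxyprop-2-yl hydroperoxide, itself made from 2-methoxypropene and H2O2. This SN2 reaction with inversion should give the protected (11S)-peroxide F6. TsOH in MeOH then releases the hydroperoxide, closes it on the C8 ketone and methylates the hemiketal, rejoining the route at 23.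

3. Step 15. What may go wrong: epoxidation of the trisubstituted alkenes by the oxidant, or Lewis-acid-induced retro-addition (ionisation of the C7–C8 bond) or peroxide fragmentation of the β-peroxy ketone. The fallback is enzymatic oxygen insertion: a Baeyer–Villiger monooxygenase (phenylacetone or cyclohexanone monooxygenase, NADPH recycled with glucose-6-phosphate dehydrogenase, buffer with cosolvent) converts methyl ketones into acetates without touching alkenes or peroxides. It sets out from 25 and comes back at 26; this fallback makes no new compound (F0).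

**Further compounds**

F1 | step 14 | (4S,5S)-5-ethenyl-4-[(2Z,4R)-4-hydroxy-3-methyl-7-oxooct-2-en-1-yl]-3-methylidenedihydrofuran-2(3H)-one | C=C1C(=O)O[C@@H](C=C)[C@H]1C/C=C(/C)[C@H](O)CCC(C)=O
F2 | step 14 | (4S,5S)-5-ethenyl-4-{(Z)-3-[(3S)-6-methoxy-6-methyl-1,2-dioxan-3-yl]but-2-en-1-yl}-3-methylidenedihydrofuran-2(3H)-one | C=C1C(=O)O[C@@H](C=C)[C@H]1C/C=C(/C)[C@@H]2CCC(C)(OC)OO2
F3 | step 14 | (Z)-trimethyl[(6-methylhepta-2,6-dien-2-yl)oxy]silane | C=C(C)CC/C=C(/C)O[Si](C)(C)C
F4 | step 14 | acyclic β-peroxy ketone: F2 joined at C8 (R) to C7 (R) of the acetyl-bearing chain with terminal 2-methylallyl end | C=C1C(=O)O[C@@H](C=C)[C@H]1C/C=C(/C)[C@@H]2CC[C@@](C)(OO2)[C@@H](CCC(C)=C)C(C)=O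
F5 | step 14 | C7 acetate of F4 (metathesis precursor) | C=C1C(=O)O[C@@H](C=C)[C@H]1C/C=C(/C)[C@@H]2CC[C@@](C)(OO2)[C@@H](CCC(C)=C)OC(C)=O
F6 | step 12 | (11S)-(2-methoxyprop-2-yl)peroxy derivative of 19 | C=C1C(=O)O[C@@H](/C=C(\C)CCCC(C)=O)[C@H]1C/C=C(/C)[C@H](CCC(C)=O)OOC(C)(C)OC
F0 | step 15 | none | none
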